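From an earlier run you would carry over how the starting material divides, rather than how fast it went.

| setting | north | west | south-east |
|---|---|---|---|
| starting material | 0.094 M | 0.094 M | 0.094 M |
| protic impurity | 0.0282 M | 0.0282 M | 0.0282 M |
| time | 3.0 d | 3.0 d | 3.0 d |
| remark | at 80 °C until 2.0 d, from then on at 50 °C |  |  |
| temperature |  | 50 °C | 80 °C |

    starting material + protic impurity → quenched substrate (k1 = 4.2 M⁻¹ h⁻¹, Ea1 = 69.0 kJ mol⁻¹)
    starting material → side product (k2 = 0.91 h⁻¹, Ea2 = 105 kJ mol⁻¹)
    starting material → target (k3 = 0.98 h⁻¹, Ea3 = 99.0 kJ mol⁻¹)
    (constants at 50 °C)

- all constants are for 50 °C and move with temperature by the activation energies

- which flask leads in share of target in all that became target or side product ("all alike" within 1.5 percentage points) (north / west / south-east / all alike)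
- share of target in all that became target or side product, north
- share of target in all that became target or side product, west
- share of target in all that became target or side product, south-east

- Write k_t and k_s for the first-order constants to target and to side product, and ρ = k_t/k_s for the selectivity factor. Both rates are proportional to the same concentration of starting material, so dividing one rate law by the other cancels that concentration, and integrating gives target over side product equal to ρ at a fixed temperature, with share ρ/(1+ρ); in west the quench path leaves that share unchanged.
- At 50 °C, ρ_cold is 1.08. Heating to 80 °C speeds the target step by 23 and the side step by 28, a larger factor, which gives ρ_hot, the selectivity factor at 80 °C, of 0.891.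
- So I reckon 51.9% for west and 47.1% for south-east. These are the upper and lower bounds for north, whose product forms at those two temperatures.
- To tighten the bracket, take the lifetime of starting material at 80 °C from the two first-order paths, 1/(k_s+k_t) = 0.0210 h, an upper figure, with the quench, 1.05 h⁻¹ at the start, as one more loss on top. North cools at 2.0 d, after 2286 such lifetimes, so north's share falls onto the lower bound and I expect west to lead.
- The forecast gave 47.1% for north, 51.9% for west and 47.1% for south-east, with west ahead, which puts north at the foot of my bracket: “north matches south-east and the cooler west flask leads”.
- The simulation gives 47.1% for north, 51.9% for west and 47.1% for south-east, with west ahead. North's starting material already reads 0% at 2.00 d, when it cools. In north, 2.08% of the charge became quenched substrate by 3.00 d, and splitting the remainder in the ratio ρ_hot gives 46.1% target, where the flask reads 46.1%. A neighbour of north charged with 0.070 M of protic impurity reads 5.02% quenched substrate, so ρ_hot gives 50.2% side product, and that neighbour reads 50.2%.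

The numbers are those of an exercise; no experiment stands behind them.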